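**Plan**
1. Retrosynthesis: cut the C-8 ester, the C-12 acid (back to a lactol), the two exocyclic methylenes (C-3, C-13), the C-10–vinyl bond (conjugate addition to a C-8 enone), then the ring bond C-8–C-9, then C-5–C-10, C-4=C-5 and C-7–C-8.
2. Feature used for the ring bond: C-9 is a bare CH2 between the oxygenated C-8 and the quaternary C-10 carrying CH3 and vinyl. This is the retron of a 3-methylenecyclohexanol, i.e. an aldehyde (C-8) plus an isopropenyl group (C-9, C-10, C-14) on C-5.
3. Forward: the γ-lactone of a chiral butenolide (O–C-6, C-7, C-11, C-12) serves as a temporary ring. C-8 (masked aldehyde), C-4/C-15 and the isopropenyl group are added, the cyclohexane (C-5 to C-10) is closed by a carbonyl-ene reaction, and the exocyclic alkene is moved into a C-8 enone for the vinyl addition.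
4. End game: reduction to the axial C-8 alcohol, double α-methylenation, reduction of lactone and ester to lactol and allylic alcohol, esterification, and oxidation of the lactol to the free hydroxy acid.
5. Stereochemistry: C-6 from (S)-5-(hydroxymethyl)butenolide; C-7 by anti radical addition; C-5 by ligand-controlled rhodium-catalysed addition; C-10 and C-8 by axial cuprate attack and equatorial hydride attack on the rigid trans-fused bicycle.

Key step: step 7

Remark: carbons are numbered as in the elemane skeleton (C-1/C-2 vinyl on C-10, C-3 and C-15 on C-4, ring C-5 to C-10, C-11/C-12/C-13 on C-7, C-14 methyl); the hemiacetal carbon C-12 of 28–30, 41 and 42 is expected as an anomeric mixture and is written without configuration.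

**Step 1**
Reactants: 1 (5S)-5-(hydroxymethyl)furan-2(5H)-one; 2 tert-butyl(chloro)dimethylsilane
Product: 3 (5S)-5-{[tert-butyl(dimethyl)silyl]oxymethyl}furan-2(5H)-one
Conditions: TBSCl, imidazole, CH2Cl2, 0 °C → rt
Reagents that add atoms: tert-butyl(chloro)dimethylsilane, CC(C)(C)[Si](C)(C)Cl
Why: Standard silylation of the primary alcohol; the bulky CH2OTBS group is what should make the next radical addition anti-selective.

**Step 2**
Reactants: 3; 4 1,3-dioxolane
Product: 5 (4S,5S)-5-{[tert-butyl(dimethyl)silyl]oxymethyl}-4-(1,3-dioxolan-2-yl)oxolan-2-one (4,5-trans)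
Conditions: hν (medium-pressure Hg lamp, Pyrex), benzophenone (10 mol%), 1,3-dioxolane as solvent, degassed, 10 °C
Reagents that add atoms: 1,3-dioxolane, C1COCO1
Why: Benzophenone-sensitised photochemical conjugate addition: the nucleophilic dioxolan-2-yl radical should add to the butenolide β-carbon anti to the CH2OTBS group (closely precedented on 5-substituted furanones), setting C-7 trans to C-6 and installing C-8 as a masked aldehyde.

**Step 3**
Reactants: 5
Product: 6 (4S,5S)-4-(1,3-dioxolan-2-yl)-5-(hydroxymethyl)oxolan-2-one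
Conditions: HF·pyridine, pyridine, THF, 0 °C → rt
Reagents that add atoms: none
Why: Buffered fluoride cleavage of the primary silyl ether should leave the lactone and the dioxolane untouched.

**Step 4**
Reactants: 6; 7 methyl (triphenylphosphoranylidene)acetate
Product: 9 methyl (2E)-3-[(2R,3S)-3-(1,3-dioxolan-2-yl)-5-oxooxolan-2-yl]prop-2-enoate, via aldehyde 8 (not isolated)
Conditions: Dess–Martin periodinane, CH2Cl2, 0 °C → rt; then ylide 7 (2.5 equiv), rt
Reagents that add atoms: methyl (triphenylphosphoranylidene)acetate, COC(=O)C=P(c1ccccc1)(c1ccccc1)c1ccccc1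
Why: Dess–Martin oxidation followed in the same flask by Wittig olefination with a stabilised ylide (E-selective); telescoping should avoid epimerisation of the α-acyloxy aldehyde at C-6.

**Step 5**
Reactants: 9; 10 potassium trifluoro(prop-1-en-2-yl)borate
Product: 11 methyl (3R)-3-[(2R,3S)-3-(1,3-dioxolan-2-yl)-5-oxooxolan-2-yl]-4-methylpent-4-enoate
Conditions: [Rh(cod)2]PF6 (5 mol%), (S)-BINAP (6 mol%), toluene/H2O 10:1, 100 °C
Reagents that add atoms: potassium trifluoro(prop-1-en-2-yl)borate, [K+].C=C(C)[B-](F)(F)F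
Why: Rhodium-catalysed conjugate addition of an alkenyltrifluoroborate to an enoate (transmetalation, carbometalation, protonation by water); C-5 is set by the chiral bisphosphine, (S)-BINAP being expected from the accepted face-selection model for E-acceptors to deliver the alkenyl group to the α-si face (3R), and rhodium should not cause the loss of the γ-acyloxy group that cuprates can.

**Step 6**
Reactants: 11; 12 water
Product: 13 methyl (3R)-3-[(2R,3S)-3-formyl-5-oxooxolan-2-yl]-4-methylpent-4-enoate
Conditions: 2 M HCl/THF 1:4, rt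
Reagents that add atoms: water, O
Why: Acid-catalysed acetal hydrolysis unmasks the C-8 aldehyde; lactone, ester and isopropenyl group should tolerate dilute acid at room temperature.

**Step 7**
Reactants: 13
Product: 14 methyl 2-[(3aR,4R,7R,7aR)-4-hydroxy-6-methylidene-2-oxooctahydro-1-benzofuran-7-yl]acetate (trans-fused)
Conditions: Me2AlCl (3 equiv), CH2Cl2, −78 → −20 °C; then 1 M HCl
Reagents that add atoms: none
Why: Me2AlCl binds the aldehyde oxygen and the terminal CH2 (C-9) of the isopropenyl group attacks C-8 while an allylic hydrogen of the methyl group (C-14) passes to oxygen in a concerted, asynchronous carbonyl-ene process; loss of methane from the aluminium–alcohol complex then makes the step irreversible and removes the proton source for cationic side reactions. The closest known reaction type is the Lewis-acid-promoted type 2 intramolecular carbonyl-ene cyclisation of 5-methylhex-5-enal-type aldehydes to 3-methylenecyclohexanols. The cyclohexane closes 6-exo-trig at the carbonyl group (the oxygen stays outside the ring) with both ene carbons C-9 and C-10 inside the new ring, and the trans-fused γ-lactone enforces a chair transition state with C-6–O and C-7–C-11 equatorial and the C-5 side chain axial. The only new stereocentre, C-8, should be set by that chair: the aluminium-bound oxygen must be axial to reach the C-14 hydrogen, giving the axial (4R) alcohol, but either epimer is usable because this centre is oxidised in step 8. The step needs chemoselectivity and regioselective hydrogen transfer: the isopropenyl group is the only alkene in 13 (the methylidene groups of the target are still absent, ester and lactone are inert), and transfer of the ring hydrogen at C-5 would require a boat, so the exocyclic alkene that later becomes the C-14 methyl and the C-9/C-10 enone should dominate.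

**Step 8**
Reactants: 14
Product: 16 methyl 2-[(3aS,7R,7aR)-6-methyl-2,4-dioxo-2,3,3a,4,7,7a-hexahydro-1-benzofuran-7-yl]acetate, via β,γ-enone 15 (not isolated)
Conditions: Dess–Martin periodinane, CH2Cl2, rt; then p-TsOH·H2O (10 mol%), rt
Reagents that add atoms: none
Why: Dess–Martin oxidation erases C-8 (both epimers converge) and acid-catalysed migration of the exocyclic alkene into conjugation (via the dienol) should give the 3-methylcyclohexenone; acid is chosen over base to avoid E1cB loss of the β-acyloxy group.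

**Step 9**
Reactants: 16; 17 vinylmagnesium bromide; 18 chlorotrimethylsilane
Product: 20 methyl 2-[(3aS,6R,7R,7aR)-6-ethenyl-6-methyl-2,4-dioxooctahydro-1-benzofuran-7-yl]acetate, via silyl enol ether 19 (not isolated)
Conditions: CH2=CHMgBr (3 equiv), CuBr·SMe2 (20 mol%), Me3SiCl (3 equiv), THF, −78 °C; then 1 M HCl, 0 °C
Reagents that add atoms: vinylmagnesium bromide, C=C[Mg]Br
Why: Copper-catalysed conjugate addition of a vinyl Grignard reagent to the β-methyl enone creates the quaternary C-10; in the rigid trans-fused bicycle the C-5 side chain is pseudo-axial on the lower face, so axial attack should occur anti to it (vinyl trans to the C-5 substituent, methyl equatorial).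

**Step 10**
Reactants: 20; 18 chlorotrimethylsilane
Product: 22 methyl 2-[(3aS,4R,6R,7R,7aR)-6-ethenyl-6-methyl-2-oxo-4-[(trimethylsilyl)oxy]octahydro-1-benzofuran-7-yl]acetate, via lithium alkoxide 21 (not isolated)
Conditions: LiBH(s-Bu)3 (1.2 equiv), THF, −78 °C; then Me3SiCl (2 equiv), −78 → 0 °C
Reagents that add atoms: chlorotrimethylsilane, C[Si](C)(C)Cl
Why: The bulky trialkylborohydride should attack the ketone from the equatorial direction because the axial face is blocked by the 1,3-diaxial vinyl group, giving the axial C-8 alkoxide, which is capped in situ as its silyl ether for the enolate and lactol stages.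

**Step 11**
Reactants: 22; 23 N,N-dimethylmethaniminium iodide (Eschenmoser's salt); 24 iodomethane
Product: 27 methyl 2-[(3aS,4R,6R,7S,7aR)-6-ethenyl-6-methyl-3-methylidene-2-oxo-4-[(trimethylsilyl)oxy]octahydro-1-benzofuran-7-yl]prop-2-enoate, via bis-Mannich base 25 (not isolated), via bis-ammonium diiodide 26 (not isolated)
Conditions: LiN(i-Pr)2 (2.5 equiv), THF, −78 °C (inverse addition); CH2=NMe2+ I− (3 equiv), −78 °C → rt; then MeI (excess), rt; then DBU, CH2Cl2, rt
Reagents that add atoms: N,N-dimethylmethaniminium iodide, C=[N+](C)C.[I-]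
Why: Double α-methylenation by Mannich reaction of the lactone and ester lithium enolates, N-methylation and elimination of trimethylamine; each carbonyl has a single α-CH2, and C-5 and C-7 are β-carbons that cannot epimerise.

**Step 12**
Reactants: 27
Product: 28 2-[(3aS,4R,6R,7S,7aR)-6-ethenyl-2-hydroxy-6-methyl-3-methylidene-4-[(trimethylsilyl)oxy]octahydro-1-benzofuran-7-yl]prop-2-en-1-ol (lactol, C-2 epimers)
Conditions: i-Bu2AlH (5 equiv), CH2Cl2, −78 °C; aq. potassium sodium tartrate
Reagents that add atoms: none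
Why: At −78 °C the aluminium hydride should stop at the lactol (stable tetrahedral aluminate) and reduce the acrylate 1,2 to the allylic alcohol, bringing C-12 to the aldehyde level and C-15 to its final alcohol level.

**Step 13**
Reactants: 28; 2 tert-butyl(chloro)dimethylsilane
Product: 29 bis-TBS ether of 28 (anomeric O-12 and O-15 silylated, C-8 OTMS retained)
Conditions: TBSCl (2.5 equiv), imidazole, DMF, 0 °C → rt
Reagents that add atoms: tert-butyl(chloro)dimethylsilane, CC(C)(C)[Si](C)(C)Cl
Why: Silylation of the primary allylic alcohol and the hemiacetal hydroxyl locks the lactol ring on O-6 before C-8 is freed, so it cannot transpose to O-8 through the open aldehyde.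

**Step 14**
Reactants: 29
Product: 30 (3aR,4R,6R,7S,7aR)-2-{[tert-butyl(dimethyl)silyl]oxy}-7-(3-{[tert-butyl(dimethyl)silyl]oxy}prop-1-en-2-yl)-6-ethenyl-6-methyl-3-methylideneoctahydro-1-benzofuran-4-ol
Conditions: K2CO3 (0.2 equiv), MeOH, 0 °C
Reagents that add atoms: none
Why: Base-catalysed methanolysis should remove only the labile trimethylsilyl ether, freeing the C-8 alcohol under non-acidic conditions that cannot transpose the acetal.

**Step 15**
Reactants: 31 3-methylfuran-2(5H)-one; 32 potassium hydroxide; 33 4-methoxybenzyl chloride; 34 acetic anhydride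
Product: 37 4-methoxybenzyl (2Z)-4-(acetyloxy)-2-methylbut-2-enoate, via potassium carboxylate 35 (not isolated), via hydroxy ester 36 (not isolated)
Conditions: KOH (1.0 equiv), MeOH/H2O, rt, evaporate; 4-MeOC6H4CH2Cl, Bu4NI (cat.), DMF, rt; then Ac2O, pyridine, 0 °C
Reagents that add atoms: potassium hydroxide, [K+].[OH-]; 4-methoxybenzyl chloride, COc1ccc(CCl)cc1; acetic anhydride, CC(=O)OC(C)=O
Why: Saponification of the butenolide gives the hydroxy carboxylate with the Z geometry fixed by the ring; O-alkylation of the carboxylate and immediate acetylation of the alcohol should trap the open form before relactonisation.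

**Step 16**
Reactants: 37
Product: 38 (2Z)-4-(acetyloxy)-2-methylbut-2-enoic acid
Conditions: CF3CO2H, anisole, CH2Cl2, 0 °C
Reagents that add atoms: none
Why: Acidolysis of the 4-methoxybenzyl ester (cation scavenged by anisole) should free the acid without touching the allylic acetate or the Z-alkene.

**Step 17**
Reactants: 30; 38; 39 2,4,6-trichlorobenzoyl chloride
Product: 41 (3aR,4R,6R,7S,7aR)-2-{[tert-butyl(dimethyl)silyl]oxy}-7-(3-{[tert-butyl(dimethyl)silyl]oxy}prop-1-en-2-yl)-6-ethenyl-6-methyl-3-methylideneoctahydro-1-benzofuran-4-yl (2Z)-4-(acetyloxy)-2-methylbut-2-enoate, via mixed anhydride 40 (not isolated)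
Conditions: 38, 2,4,6-trichlorobenzoyl chloride, Et3N, toluene, rt; then 30, toluene, 80 °C (no nucleophilic amine catalyst)
Reagents that add atoms: (2Z)-4-(acetyloxy)-2-methylbut-2-enoic acid, OC(=O)/C(C)=C\COC(C)=O
Why: Yamaguchi esterification through the mixed anhydride, run without a nucleophilic catalyst so that the angelate-type acyl group is not isomerised by addition–elimination; heating is meant to overcome the hindered axial alcohol, and C-8 keeps its configuration.

**Step 18**
Reactants: 41
Product: 42 (3aR,4R,6R,7S,7aR)-6-ethenyl-2-hydroxy-7-(3-hydroxyprop-1-en-2-yl)-6-methyl-3-methylideneoctahydro-1-benzofuran-4-yl (2Z)-4-(acetyloxy)-2-methylbut-2-enoate (lactol)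
Conditions: HF·pyridine, THF, 0 °C → rt
Reagents that add atoms: none
Why: Fluoride should cleave the anomeric and the primary silyl ethers while all three esters survive, giving the lactol in equilibrium with the hydroxy enal.

**Step 19**
Reactants: 42; 43 sodium chlorite
Product: 44 2-[(1S,2R,3S,4R,6R)-6-{[(2Z)-4-(acetyloxy)-2-methylbut-2-enoyl]oxy}-4-ethenyl-2-hydroxy-3-(3-hydroxyprop-1-en-2-yl)-4-methylcyclohexyl]prop-2-enoic acid (CNP0261293.1)
Conditions: NaClO2, NaH2PO4, 2-methylbut-2-ene, t-BuOH/H2O, 0 °C → rt; work-up at pH 5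
Reagents that add atoms: sodium chlorite, [Na+].[O-]Cl=O
Why: Pinnick oxidation of the open aldehyde form should give the α-substituted acrylic acid with C-6–OH free; the scavenger protects the alkenes, the buffered medium spares the esters, and closure to the trans-fused lactone is expected to be slow.

**Compound list**
1 | (5S)-5-(hydroxymethyl)furan-2(5H)-one | O=C1C=C[C@@H](CO)O1 | starting material
2 | tert-butyl(chloro)dimethylsilane | CC(C)(C)[Si](C)(C)Cl | starting material
3 | (5S)-5-{[tert-butyl(dimethyl)silyl]oxymethyl}furan-2(5H)-one | O=C1C=C[C@@H](CO[Si](C)(C)C(C)(C)C)O1 | intermediate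
4 | 1,3-dioxolane | C1COCO1 | starting material
5 | (4S,5S)-5-{[tert-butyl(dimethyl)silyl]oxymethyl}-4-(1,3-dioxolan-2-yl)oxolan-2-one | O=C1C[C@H](C2OCCO2)[C@@H](CO[Si](C)(C)C(C)(C)C)O1 | intermediate
6 | (4S,5S)-4-(1,3-dioxolan-2-yl)-5-(hydroxymethyl)oxolan-2-one | O=C1C[C@H](C2OCCO2)[C@@H](CO)O1 | intermediate
7 | methyl (triphenylphosphoranylidene)acetate | COC(=O)C=P(c1ccccc1)(c1ccccc1)c1ccccc1 | starting material
8 | (2S,3S)-3-(1,3-dioxolan-2-yl)-5-oxooxolane-2-carbaldehyde | O=C1C[C@H](C2OCCO2)[C@@H](C=O)O1 | intermediate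
9 | methyl (2E)-3-[(2R,3S)-3-(1,3-dioxolan-2-yl)-5-oxooxolan-2-yl]prop-2-enoate | O=C1C[C@H](C2OCCO2)[C@@H](/C=C/C(=O)OC)O1 | intermediate
10 | potassium trifluoro(prop-1-en-2-yl)borate | [K+].C=C(C)[B-](F)(F)F | starting material
11 | methyl (3R)-3-[(2R,3S)-3-(1,3-dioxolan-2-yl)-5-oxooxolan-2-yl]-4-methylpent-4-enoate | O=C1C[C@H](C2OCCO2)[C@@H]([C@H](CC(=O)OC)C(C)=C)O1 | intermediate
12 | water | O | starting material
13 | methyl (3R)-3-[(2R,3S)-3-formyl-5-oxooxolan-2-yl]-4-methylpent-4-enoate | O=C1C[C@H](C=O)[C@@H]([C@H](CC(=O)OC)C(C)=C)O1 | intermediate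
14 | methyl 2-[(3aR,4R,7R,7aR)-4-hydroxy-6-methylidene-2-oxooctahydro-1-benzofuran-7-yl]acetate | O=C1C[C@H]2[C@H](O1)[C@H](CC(=O)OC)C(=C)C[C@H]2O | intermediate
15 | methyl 2-[(3aS,7R,7aR)-6-methylidene-2,4-dioxooctahydro-1-benzofuran-7-yl]acetate | O=C1C[C@H]2[C@H](O1)[C@H](CC(=O)OC)C(=C)CC2=O | intermediate
16 | methyl 2-[(3aS,7R,7aR)-6-methyl-2,4-dioxo-2,3,3a,4,7,7a-hexahydro-1-benzofuran-7-yl]acetate | O=C1C[C@H]2[C@H](O1)[C@H](CC(=O)OC)C(C)=CC2=O | intermediate
17 | vinylmagnesium bromide | C=C[Mg]Br | starting material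
18 | chlorotrimethylsilane | C[Si](C)(C)Cl | starting material
19 | trimethylsilyl enol ether (C-8/C-9) of ketone 20 | O=C1C[C@H]2[C@H](O1)[C@H](CC(=O)OC)[C@@](C)(C=C)C=C2O[Si](C)(C)C | intermediate
20 | methyl 2-[(3aS,6R,7R,7aR)-6-ethenyl-6-methyl-2,4-dioxooctahydro-1-benzofuran-7-yl]acetate | O=C1C[C@H]2[C@H](O1)[C@H](CC(=O)OC)[C@@](C)(C=C)CC2=O | intermediate
21 | lithium alkoxide of the axial (4R) alcohol from 20 | O=C1C[C@H]2[C@H](O1)[C@H](CC(=O)OC)[C@@](C)(C=C)C[C@H]2[O-].[Li+] | intermediate
22 | methyl 2-[(3aS,4R,6R,7R,7aR)-6-ethenyl-6-methyl-2-oxo-4-[(trimethylsilyl)oxy]octahydro-1-benzofuran-7-yl]acetate | O=C1C[C@H]2[C@H](O1)[C@H](CC(=O)OC)[C@@](C)(C=C)C[C@H]2O[Si](C)(C)C | intermediate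
23 | N,N-dimethylmethaniminium iodide | C=[N+](C)C.[I-] | starting material
24 | iodomethane | CI | starting material
25 | bis(dimethylaminomethyl) derivative of 22 (at C-11 and C-4, epimers) | O=C1C(CN(C)C)[C@H]2[C@H](O1)[C@H](C(CN(C)C)C(=O)OC)[C@@](C)(C=C)C[C@H]2O[Si](C)(C)C | intermediate
26 | bis(trimethylammoniomethyl) diiodide from 25 | O=C1C(C[N+](C)(C)C)[C@H]2[C@H](O1)[C@H](C(C[N+](C)(C)C)C(=O)OC)[C@@](C)(C=C)C[C@H]2O[Si](C)(C)C.[I-].[I-] | intermediate
27 | methyl 2-[(3aS,4R,6R,7S,7aR)-6-ethenyl-6-methyl-3-methylidene-2-oxo-4-[(trimethylsilyl)oxy]octahydro-1-benzofuran-7-yl]prop-2-enoate | O=C1C(=C)[C@H]2[C@H](O1)[C@H](C(=C)C(=O)OC)[C@@](C)(C=C)C[C@H]2O[Si](C)(C)C | intermediate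
28 | 2-[(3aS,4R,6R,7S,7aR)-6-ethenyl-2-hydroxy-6-methyl-3-methylidene-4-[(trimethylsilyl)oxy]octahydro-1-benzofuran-7-yl]prop-2-en-1-ol | OC1C(=C)[C@H]2[C@H](O1)[C@H](C(=C)CO)[C@@](C)(C=C)C[C@H]2O[Si](C)(C)C | intermediate
29 | bis-TBS ether of 28 (O-12 anomeric and O-15), C-8 OTMS | CC(C)(C)[Si](C)(C)OC1C(=C)[C@H]2[C@H](O1)[C@H](C(=C)CO[Si](C)(C)C(C)(C)C)[C@@](C)(C=C)C[C@H]2O[Si](C)(C)C | intermediate
30 | (3aR,4R,6R,7S,7aR)-2-{[tert-butyl(dimethyl)silyl]oxy}-7-(3-{[tert-butyl(dimethyl)silyl]oxy}prop-1-en-2-yl)-6-ethenyl-6-methyl-3-methylideneoctahydro-1-benzofuran-4-ol | CC(C)(C)[Si](C)(C)OC1C(=C)[C@H]2[C@H](O1)[C@H](C(=C)CO[Si](C)(C)C(C)(C)C)[C@@](C)(C=C)C[C@H]2O | intermediate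
31 | 3-methylfuran-2(5H)-one | CC1=CCOC1=O | starting material
32 | potassium hydroxide | [K+].[OH-] | starting material
33 | 4-methoxybenzyl chloride | COc1ccc(CCl)cc1 | starting material
34 | acetic anhydride | CC(=O)OC(C)=O | starting material
35 | potassium (2Z)-4-hydroxy-2-methylbut-2-enoate | [K+].[O-]C(=O)/C(C)=C\CO | intermediate
36 | 4-methoxybenzyl (2Z)-4-hydroxy-2-methylbut-2-enoate | COc1ccc(COC(=O)/C(C)=C\CO)cc1 | intermediate
37 | 4-methoxybenzyl (2Z)-4-(acetyloxy)-2-methylbut-2-enoate | COc1ccc(COC(=O)/C(C)=C\COC(C)=O)cc1 | intermediate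
38 | (2Z)-4-(acetyloxy)-2-methylbut-2-enoic acid | OC(=O)/C(C)=C\COC(C)=O | intermediate
39 | 2,4,6-trichlorobenzoyl chloride | O=C(Cl)c1c(Cl)cc(Cl)cc1Cl | starting material
40 | (2Z)-4-(acetyloxy)-2-methylbut-2-enoic 2,4,6-trichlorobenzoic anhydride | O=C(OC(=O)/C(C)=C\COC(C)=O)c1c(Cl)cc(Cl)cc1Cl | intermediate
41 | (2Z)-4-(acetyloxy)-2-methylbut-2-enoate ester of 30 at O-8 | CC(C)(C)[Si](C)(C)OC1C(=C)[C@H]2[C@H](O1)[C@H](C(=C)CO[Si](C)(C)C(C)(C)C)[C@@](C)(C=C)C[C@H]2OC(=O)/C(C)=C\COC(C)=O | intermediate
42 | (3aR,4R,6R,7S,7aR)-6-ethenyl-2-hydroxy-7-(3-hydroxyprop-1-en-2-yl)-6-methyl-3-methylideneoctahydro-1-benzofuran-4-yl (2Z)-4-(acetyloxy)-2-methylbut-2-enoate | OC1C(=C)[C@H]2[C@H](O1)[C@H](C(=C)CO)[C@@](C)(C=C)C[C@H]2OC(=O)/C(C)=C\COC(C)=O | intermediate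
43 | sodium chlorite | [Na+].[O-]Cl=O | starting material
44 | 2-[(1S,2R,3S,4R,6R)-6-{[(2Z)-4-(acetyloxy)-2-methylbut-2-enoyl]oxy}-4-ethenyl-2-hydroxy-3-(3-hydroxyprop-1-en-2-yl)-4-methylcyclohexyl]prop-2-enoic acid | C=C[C@@]1(C)C[C@@H](OC(=O)/C(C)=C\COC(C)=O)[C@@H](C(=C)C(=O)O)[C@H](O)[C@@H]1C(=C)CO | target

**Step count and risks**
Total: 19 steps. Longest linear sequence: 17 steps (steps 1–14 and 17–19); steps 15–16 make the side-chain acid.

Step 7 (key ring closure). The strain of closing a six-membered ring onto the trans-disubstituted lactone may slow the ene reaction, so that a stepwise cationic pathway (proton loss from C-5) or elimination of the β-acyloxy group from the activated aldehyde competes. Fallback: set out from aldehyde 13, oxidise it (NaClO2, NaH2PO4, 2-methylbut-2-ene) to (2R,3S)-2-[(3R)-5-methoxy-2-methyl-5-oxopent-1-en-3-yl]-5-oxooxolane-3-carboxylic acid F3. Activate F3 with trifluoroacetic anhydride to the mixed trifluoroacetic anhydride F4, whose acylium character should drive a Friedel–Crafts-type intramolecular acylation of the isopropenyl CH2. Proton loss and brief treatment with Et3N should give the conjugated enone directly, so this route comes back at compound 16 and bypasses 14 and step 8.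

Step 5 (isopropenyl addition). Transmetalation and insertion of the 1,1-disubstituted alkenyl group may be sluggish on this hindered enoate, and the neighbouring stereocentre may erode catalyst control. Fallback: set out from alcohol 6, oxidise as in step 4 to aldehyde 8 and condense it with dimethyl malonate (TiCl4, pyridine, Knoevenagel) to dimethyl 2-{[(2R,3S)-3-(1,3-dioxolan-2-yl)-5-oxooxolan-2-yl]methylidene}propanedioate F1. Uncatalysed 1,4-addition of CH2=C(CH3)MgBr at −78 °C, under substrate control (A(1,3) strain holds C-6–H in the alkene plane and the nucleophile should attack anti to ring carbon C-7), gives dimethyl 2-{(1R)-1-[(2R,3S)-3-(1,3-dioxolan-2-yl)-5-oxooxolan-2-yl]-2-methylprop-2-en-1-yl}propanedioate F2. Krapcho dealkoxycarbonylation (LiCl, wet DMSO, heat) comes back to compound 11.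

Step 17 (esterification). Acylation of the hindered axial C-8 alcohol may stall, and forcing conditions may isomerise the Z-acyl group to E. Fallback: set out from alcohol 30 and acylate it with the small 2-[bis(2,2,2-trifluoroethoxy)phosphoryl]propanoyl chloride (pyridine, CH2Cl2) to the 2-[bis(2,2,2-trifluoroethoxy)phosphoryl]propanoate of alcohol 30 F5. A Still–Gennari olefination with 2-oxoethyl acetate (KN(SiMe3)2, 18-crown-6, THF, −78 °C) then builds the Z-trisubstituted alkene on the substrate and comes back to compound 41.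

**Further compounds**
F1 | step 5 | dimethyl 2-{[(2R,3S)-3-(1,3-dioxolan-2-yl)-5-oxooxolan-2-yl]methylidene}propanedioate | O=C1C[C@H](C2OCCO2)[C@@H](C=C(C(=O)OC)C(=O)OC)O1
F2 | step 5 | dimethyl 2-{(1R)-1-[(2R,3S)-3-(1,3-dioxolan-2-yl)-5-oxooxolan-2-yl]-2-methylprop-2-en-1-yl}propanedioate | O=C1C[C@H](C2OCCO2)[C@@H]([C@H](C(C(=O)OC)C(=O)OC)C(C)=C)O1
F3 | step 7 | (2R,3S)-2-[(3R)-5-methoxy-2-methyl-5-oxopent-1-en-3-yl]-5-oxooxolane-3-carboxylic acid | O=C1C[C@H](C(=O)O)[C@@H]([C@H](CC(=O)OC)C(C)=C)O1
F4 | step 7 | mixed trifluoroacetic anhydride of F3 | O=C1C[C@H](C(=O)OC(=O)C(F)(F)F)[C@@H]([C@H](CC(=O)OC)C(C)=C)O1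
F5 | step 17 | 2-[bis(2,2,2-trifluoroethoxy)phosphoryl]propanoate of alcohol 30 | CC(C)(C)[Si](C)(C)OC1C(=C)[C@H]2[C@H](O1)[C@H](C(=C)CO[Si](C)(C)C(C)(C)C)[C@@](C)(C=C)C[C@H]2OC(=O)C(C)P(=O)(OCC(F)(F)F)OCC(F)(F)F
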